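The route rests on disconnecting ring B (C5–C10) at C9–C10, together with C4–C5 of ring A and the C8–O bond. This unravels the trans-decalin to an acyclic E,E-diene epoxide ester. In one operation a Lewis acid opens the epoxide, and a cation–olefin cascade closes ring A, then ring B, and traps C8 as a temporary δ-lactone. The step exploits the antiperiplanar chain C3–C4–C5–C10–C9–C8: all five ring stereocentres derive from two E-alkenes and one Sharpless epoxidation, and the E-CH2O group becomes the equatorial C18. The precursor is a farnesylacetate-derived silyloxy epoxide. Afterwards O3 is removed, C18 is oxidised and the lactone is exchanged for acetate and acid.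

Key step: step 5

Remark: labdane numbering is used (ring A = C1–C5 and C10; ring B = C5–C10; side chain C11–C13; C17 on C8; C18 and C19 on C4; C20 on C10). Commercial (2E,6E)-farnesyl bromide is taken as geometrically pure, and the aluminium alkoxide at O3 of 8 is drawn as OH.

Step 1
Reactants: 1 (2E,6E)-farnesyl bromide; 2 tert-butyl acetate
Product: 4 tert-butyl (4E,8E)-5,9,13-trimethyltetradeca-4,8,12-trienoate, via lithium enolate of tert-butyl acetate 3 (not isolated)
Conditions: LDA, THF, −78 °C; then 1, DMPU, −78 → 0 °C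
Reagents that add atoms: none
Why: Ester enolate alkylation (SN2 at a primary allylic bromide) adds C12–C13 without touching the two E-alkenes, and the tert-butyl group suppresses Claisen self-condensation.

Step 2
Reactants: 4 tert-butyl (4E,8E)-5,9,13-trimethyltetradeca-4,8,12-trienoate
Product: 5 tert-butyl (4E,8E,12E)-14-hydroxy-5,9,13-trimethyltetradeca-4,8,12-trienoate
Conditions: SeO2 (cat.), t-BuOOH, salicylic acid (cat.), CH2Cl2, 0 °C → rt, stopped at partial conversion
Reagents that add atoms: selenium dioxide, O=[Se]=O (delivers the O atom, catalytic); tert-butyl hydroperoxide, CC(C)(C)OO (re-supplies it)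
Why: The Riley allylic oxidation (ene reaction, then [2,3]-sigmatropic shift) prefers the exposed gem-dimethyl alkene, and its cyclic transition state oxidises only the methyl group trans to the chain, which fixes the E geometry that later becomes the equatorial C18.

Step 3
Reactants: 5 tert-butyl (4E,8E,12E)-14-hydroxy-5,9,13-trimethyltetradeca-4,8,12-trienoate
Product: 6 tert-butyl (4E,8E)-11-[(2S,3S)-3-(hydroxymethyl)-3-methyloxiran-2-yl]-5,9-dimethylundeca-4,8-dienoate
Conditions: Ti(OiPr)4 (cat.), L-(+)-diethyl tartrate (cat.), t-BuOOH, 4 Å MS, CH2Cl2, −20 °C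
Reagents that add atoms: tert-butyl hydroperoxide, CC(C)(C)OO
Why: The Sharpless asymmetric epoxidation is hydroxyl-directed, so only the C3=C4 alkene reacts, and the L-(+)-tartrate ligand selects the face that gives the (2S,3S)-epoxy alcohol, setting C3 and C4.

Step 4
Reactants: 6 tert-butyl (4E,8E)-11-[(2S,3S)-3-(hydroxymethyl)-3-methyloxiran-2-yl]-5,9-dimethylundeca-4,8-dienoate
Product: 7 tert-butyl (4E,8E)-11-[(2S,3S)-3-(tert-butyldimethylsilyloxymethyl)-3-methyloxiran-2-yl]-5,9-dimethylundeca-4,8-dienoate
Conditions: TBSCl, imidazole, DMF, 0 °C → rt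
Reagents that add atoms: tert-butyldimethylsilyl chloride, CC(C)(C)[Si](C)(C)Cl
Why: Imidazole-promoted O-silylation masks the primary alcohol as a bulky, weakly basic ether that cannot take part as a neighbouring group at C4 and leaves both epoxide stereocentres untouched.

Step 5
Reactants: 7 tert-butyl (4E,8E)-11-[(2S,3S)-3-(tert-butyldimethylsilyloxymethyl)-3-methyloxiran-2-yl]-5,9-dimethylundeca-4,8-dienoate
Product: 9 3β-hydroxy-18-(tert-butyldimethylsilyloxy)-14,15,16-trinorlabdan-13,8α-olide, via bicyclic C8 carbocation 8 (not isolated)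
Conditions: MeAlCl2 (2 equiv), CH2Cl2, −78 °C; aq. work-up
Reagents that add atoms: none
Why: MeAlCl2 binds the epoxide oxygen, the C4–O bond ionises with backside participation of the C5=C10 alkene, C9 of the C8=C9 alkene attacks the developing C10 cation, and the C8 cation 8 is captured by the ester carbonyl oxygen with loss of isobutene, the released proton being scavenged by the Al–CH3 bond. The closest known reaction type is the biomimetic Lewis-acid-induced epoxy-polyene cyclisation with an internal carboxyl terminator, of the kind that converts farnesylacetic acid into its tricyclic δ-lactone. Ring A closes 6-endo-tet at the epoxide and 6-endo-trig at C5=C10, ring B then closes 6-endo-trig at C8=C9 as the last carbocycle, and the temporary lactone closes by six-membered O-attack on C8. C3 is retained from the epoxide as the equatorial 3β-OH, C4 is inverted so that the E-CH2OTBS group becomes equatorial (4α) and the methyl axial (4β), anti addition across the E C5=C10 alkene in a chair fold gives 5α-H and 10β-CH3, and anti addition across the E C8=C9 alkene gives 9α-H, 8β-CH3 and 8α-O. The step needs ionisation at C4 rather than attack at C3, and it needs full propagation: the tertiary C4, the non-participating silyl ether and the low temperature secure the first, and the chair-chair fold with a six-membered terminator secures the second.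

Step 6
Reactants: 9 3β-hydroxy-18-(tert-butyldimethylsilyloxy)-14,15,16-trinorlabdan-13,8α-olide
Product: 10 3β-(imidazol-1-ylthiocarbonyloxy)-18-(tert-butyldimethylsilyloxy)-14,15,16-trinorlabdan-13,8α-olide
Conditions: Im2C=S, DMAP (cat.), ClCH2CH2Cl, reflux
Reagents that add atoms: 1,1'-thiocarbonyldiimidazole, S=C(n1ccnc1)n1ccnc1
Why: O-Thioacylation of the only free hydroxyl is the first half of the Barton–McCombie deoxygenation, DMAP and heat overcoming the hindrance next to the quaternary C4.

Step 7
Reactants: 10 3β-(imidazol-1-ylthiocarbonyloxy)-18-(tert-butyldimethylsilyloxy)-14,15,16-trinorlabdan-13,8α-olide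
Product: 11 18-(tert-butyldimethylsilyloxy)-14,15,16-trinorlabdan-13,8α-olide
Conditions: Bu3SnH, AIBN (cat.), toluene, 110 °C
Reagents that add atoms: none
Why: In the Barton–McCombie radical deoxygenation the stannyl radical adds to C=S, the secondary C3 radical is released and abstracts H from Bu3SnH, and C3 becomes a CH2 group while no other stereocentre is involved.

Step 8
Reactants: 11 18-(tert-butyldimethylsilyloxy)-14,15,16-trinorlabdan-13,8α-olide
Product: 12 14,15,16-trinorlabdan-13,8α-olid-18-oic acid
Conditions: CrO3, H2SO4, H2O, acetone, 0 °C → rt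
Reagents that add atoms: water, O
Why: Under Jones oxidation conditions the aqueous acid cleaves the primary silyl ether and the freed alcohol is oxidised through the aldehyde hydrate to the acid, while the quaternary C4 cannot epimerise and the lactone is inert.

Step 9
Reactants: 12 14,15,16-trinorlabdan-13,8α-olid-18-oic acid
Product: 14 dibenzyl 8α-hydroxy-14,15,16-trinorlabdane-13,18-dioate, via dipotassium 8α-hydroxy-13,18-dioate salt 13 (not isolated)
Conditions: KOH (2.1 equiv), MeOH–H2O, reflux; evaporate to dryness; BnBr, DMF, rt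
Reagents that add atoms: potassium hydroxide, [K+].[OH-]; benzyl bromide, BrCc1ccccc1
Why: Saponification of the δ-lactone by acyl–oxygen cleavage keeps the configuration at C8, and SN2 O-alkylation of both carboxylates then masks C13 and C18 without passing through the free hydroxy acid, which would relactonise.

Step 10
Reactants: 14 dibenzyl 8α-hydroxy-14,15,16-trinorlabdane-13,18-dioate
Product: 15 dibenzyl 8α-acetoxy-14,15,16-trinorlabdane-13,18-dioate
Conditions: AcCl, PhNMe2, CH2Cl2, rt
Reagents that add atoms: acetyl chloride, CC(=O)Cl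
Why: O-Acylation of the equatorial tertiary alcohol by an acyl chloride, buffered by a weak non-nucleophilic amine, forms only the O–acyl bond, so C8 is untouched and neither alkoxide-induced relactonisation nor acid-induced elimination is triggered.

Step 11
Reactants: 15 dibenzyl 8α-acetoxy-14,15,16-trinorlabdane-13,18-dioate
Product: 16 8α-acetoxy-14,15,16-trinorlabdane-13,18-dioic acid (CNP0196050.1)
Conditions: H2 (1 atm), Pd/C, EtOAc, rt
Reagents that add atoms: none
Why: Catalytic hydrogenolysis of the two benzyl esters frees both acids under neutral conditions that leave the tertiary acetate and all five stereocentres unchanged.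

Compound list
1 | (2E,6E)-farnesyl bromide | CC(C)=CCC/C(C)=C/CC/C(C)=C/CBr | starting material
2 | tert-butyl acetate | CC(=O)OC(C)(C)C | starting material
3 | lithium enolate of tert-butyl acetate | [Li+].C=C([O-])OC(C)(C)C | intermediate
4 | tert-butyl (4E,8E)-5,9,13-trimethyltetradeca-4,8,12-trienoate | CC(C)=CCC/C(C)=C/CC/C(C)=C/CCC(=O)OC(C)(C)C | intermediate
5 | tert-butyl (4E,8E,12E)-14-hydroxy-5,9,13-trimethyltetradeca-4,8,12-trienoate | OC/C(C)=C/CC/C(C)=C/CC/C(C)=C/CCC(=O)OC(C)(C)C | intermediate
6 | tert-butyl (4E,8E)-11-[(2S,3S)-3-(hydroxymethyl)-3-methyloxiran-2-yl]-5,9-dimethylundeca-4,8-dienoate | OC[C@]1(C)O[C@H]1CC/C(C)=C/CC/C(C)=C/CCC(=O)OC(C)(C)C | intermediate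
7 | tert-butyl (4E,8E)-11-[(2S,3S)-3-(tert-butyldimethylsilyloxymethyl)-3-methyloxiran-2-yl]-5,9-dimethylundeca-4,8-dienoate | CC(C)(C)[Si](C)(C)OC[C@]1(C)O[C@H]1CC/C(C)=C/CC/C(C)=C/CCC(=O)OC(C)(C)C | intermediate
8 | bicyclic C8 carbocation (rings A and B closed; tert-butyl ester still open; O3–Al drawn as OH) | C[C+]1CC[C@@H]2[C@](C)(CC[C@H](O)[C@@]2(C)CO[Si](C)(C)C(C)(C)C)[C@H]1CCC(=O)OC(C)(C)C | intermediate
9 | 3β-hydroxy-18-(tert-butyldimethylsilyloxy)-14,15,16-trinorlabdan-13,8α-olide (4β-CH3; 5α-H; 8β-CH3; 9α-H; 10β-CH3) | O=C3O[C@]1(C)CC[C@@H]2[C@](C)(CC[C@H](O)[C@@]2(C)CO[Si](C)(C)C(C)(C)C)[C@H]1CC3 | intermediate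
10 | 3β-(imidazol-1-ylthiocarbonyloxy)-18-(tert-butyldimethylsilyloxy)-14,15,16-trinorlabdan-13,8α-olide | O=C3O[C@]1(C)CC[C@@H]2[C@](C)(CC[C@H](OC(=S)n4ccnc4)[C@@]2(C)CO[Si](C)(C)C(C)(C)C)[C@H]1CC3 | intermediate
11 | 18-(tert-butyldimethylsilyloxy)-14,15,16-trinorlabdan-13,8α-olide | O=C3O[C@]1(C)CC[C@@H]2[C@](C)(CCC[C@@]2(C)CO[Si](C)(C)C(C)(C)C)[C@H]1CC3 | intermediate
12 | 14,15,16-trinorlabdan-13,8α-olid-18-oic acid | O=C3O[C@]1(C)CC[C@@H]2[C@](C)(CCC[C@@]2(C)C(=O)O)[C@H]1CC3 | intermediate
13 | dipotassium 8α-hydroxy-14,15,16-trinorlabdane-13,18-dioate | [K+].[K+].O[C@]1(C)CC[C@@H]2[C@](C)(CCC[C@@]2(C)C(=O)[O-])[C@H]1CCC(=O)[O-] | intermediate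
14 | dibenzyl 8α-hydroxy-14,15,16-trinorlabdane-13,18-dioate | O[C@]1(C)CC[C@@H]2[C@](C)(CCC[C@@]2(C)C(=O)OCc3ccccc3)[C@H]1CCC(=O)OCc4ccccc4 | intermediate
15 | dibenzyl 8α-acetoxy-14,15,16-trinorlabdane-13,18-dioate | CC(=O)O[C@]1(C)CC[C@@H]2[C@](C)(CCC[C@@]2(C)C(=O)OCc3ccccc3)[C@H]1CCC(=O)OCc4ccccc4 | intermediate
16 | 8α-acetoxy-14,15,16-trinorlabdane-13,18-dioic acid (4α-COOH; 4β-CH3; 5α-H; 8β-CH3; 9α-H; 10β-CH3) | CC(=O)O[C@]1(C)CC[C@@H]2[C@](C)(CCC[C@@]2(C)C(=O)O)[C@H]1CCC(=O)O | target

Total step count: 11. Longest linear sequence: 11.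

Steps most likely to fail

(1) Step 5.
- **What may go wrong:** the cascade may stop early by proton loss after closure of ring A. The activated epoxide may rearrange by hydride shift. The alkene may attack C3 and close a five-membered ring.
- **Fallback, from 7 back to 9:** the polar trigger is replaced by a radical one. Cp2TiCl (trivalent titanium, made from Cp2TiCl2 and Mn dust in THF) opens the epoxide homolytically to the tertiary C4 radical. Two 6-endo radical closures follow in the same order, ring A and then ring B, with the bulky CH2OTBS group taking the equatorial position. Loss of a hydrogen atom from C17 should give tert-butyl 3β-hydroxy-18-(tert-butyldimethylsilyloxy)-14,15,16-trinorlabd-8(17)-en-13-oate F1. p-TsOH in CH2Cl2 then protonates C17, and the ester carbonyl captures the C8 cation from the α face to give 9.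

(2) Step 2.
- **What may go wrong:** site selectivity among three trisubstituted alkenes may be poor, and over-oxidation of the product may compete.
- **Fallback, from 4 back to 5:** the terminal isopropylidene carbon is excised and the oxidised E-terminus is rebuilt by olefination.
 - NBS in aqueous THF at 0 °C adds HOBr to the most exposed terminal alkene to give tert-butyl (4E,8E)-12-bromo-13-hydroxy-5,9,13-trimethyltetradeca-4,8-dienoate F2.
 - K2CO3 in MeOH closes it to the racemic terminal epoxide tert-butyl (4E,8E)-11-(3,3-dimethyloxiran-2-yl)-5,9-dimethylundeca-4,8-dienoate F3.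
 - HIO4 in aqueous THF cleaves this to tert-butyl (4E,8E)-5,9-dimethyl-12-oxododeca-4,8-dienoate F4.
 - A Wittig reaction with Ph3P=C(CH3)CHO in toluene gives tert-butyl (4E,8E,12E)-5,9,13-trimethyl-14-oxotetradeca-4,8,12-trienoate F5.
 - Luche reduction (NaBH4, CeCl3, MeOH) gives 5.

(3) Step 10.
- **What may go wrong:** acylation of the hindered tertiary alcohol may be slow enough for relactonisation onto the C13 ester, or elimination at C8, to compete.
- **Fallback, from 11 to 16:** the electrophilic C13 carbonyl is removed before the acetate is installed.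
 - LiAlH4 in THF reduces the lactone to 18-(tert-butyldimethylsilyloxy)-14,15,16-trinorlabdane-8α,13-diol F6.
 - Bu4NF frees 14,15,16-trinorlabdane-8α,13,18-triol F7.
 - Ac2O, DMAP and Et3N at 50 °C give 8α,13,18-triacetoxy-14,15,16-trinorlabdane F8.
 - K2CO3 in MeOH removes only the two primary acetates to give 8α-acetoxy-14,15,16-trinorlabdane-13,18-diol F9.
 - CrO3/H2SO4 in acetone oxidises both primary alcohols to give 16.

Further compounds
F1 | step 5 | tert-butyl 3β-hydroxy-18-(tert-butyldimethylsilyloxy)-14,15,16-trinorlabd-8(17)-en-13-oate | C=C1CC[C@@H]2[C@](C)(CC[C@H](O)[C@@]2(C)CO[Si](C)(C)C(C)(C)C)[C@H]1CCC(=O)OC(C)(C)C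
F2 | step 2 | tert-butyl (4E,8E)-12-bromo-13-hydroxy-5,9,13-trimethyltetradeca-4,8-dienoate (racemic) | CC(C)(O)C(Br)CC/C(C)=C/CC/C(C)=C/CCC(=O)OC(C)(C)C
F3 | step 2 | tert-butyl (4E,8E)-11-(3,3-dimethyloxiran-2-yl)-5,9-dimethylundeca-4,8-dienoate (racemic) | CC1(C)OC1CC/C(C)=C/CC/C(C)=C/CCC(=O)OC(C)(C)C
F4 | step 2 | tert-butyl (4E,8E)-5,9-dimethyl-12-oxododeca-4,8-dienoate | O=CCC/C(C)=C/CC/C(C)=C/CCC(=O)OC(C)(C)C
F5 | step 2 | tert-butyl (4E,8E,12E)-5,9,13-trimethyl-14-oxotetradeca-4,8,12-trienoate | O=C/C(C)=C/CC/C(C)=C/CC/C(C)=C/CCC(=O)OC(C)(C)C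
F6 | step 10 | 18-(tert-butyldimethylsilyloxy)-14,15,16-trinorlabdane-8α,13-diol | O[C@]1(C)CC[C@@H]2[C@](C)(CCC[C@@]2(C)CO[Si](C)(C)C(C)(C)C)[C@H]1CCCO
F7 | step 10 | 14,15,16-trinorlabdane-8α,13,18-triol | O[C@]1(C)CC[C@@H]2[C@](C)(CCC[C@@]2(C)CO)[C@H]1CCCO
F8 | step 10 | 8α,13,18-triacetoxy-14,15,16-trinorlabdane | CC(=O)O[C@]1(C)CC[C@@H]2[C@](C)(CCC[C@@]2(C)COC(C)=O)[C@H]1CCCOC(C)=O
F9 | step 10 | 8α-acetoxy-14,15,16-trinorlabdane-13,18-diol | CC(=O)O[C@]1(C)CC[C@@H]2[C@](C)(CCC[C@@]2(C)CO)[C@H]1CCCO
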